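The plan rests on opening ring C'' of the apigenin half. This 2-aryl-4-pyranone is traced to CO (C4''), an arylacetylene (C3'', C2'' and ring B'') and an iodophenol in which iodine marks C4a'' and the adjacent oxygen becomes O1''. One palladium-catalysed carbonylative alkynylation–cyclisation therefore forms C4a''–C4'', C4''–C3'' and O1''–C2'' on a finished acacetin half. The precursor is the 8-(3-iodo-4-methoxy-2,6-dioxyphenyl)flavone, used as its triacetate so that the labile iodophloroglucinol stays masked until the amine solvent releases it. The tetra-ortho-oxygenated 8,8'' axis comes from an oxidative aryllithium homocoupling, ring C from a redox-neutral ynone cyclisation, and one BCl3 step ends the route.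

Key step: step 7

Assumption: the target SMILES gives no sense for the 8,8'' axis, so the axis is built without control and every biaryl from 12 onward is racemic.

Design remarks:
- Ring C is closed from an ynone without any oxidant. An iodine/DMSO dehydrogenation of a chalcone would meet the still unsubstituted phloroglucinol-type ring and iodinate it uncontrollably.
- Iodine is introduced last and the iodo triol is acetylated in the same flask. An ortho-iodophenol this electron-rich can lose iodine to amines through its keto tautomer.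
- The two methyl ethers inherited from the starting material block the second ortho position of each acyl group, so both pyranone closures have only one possible regiochemistry.

Step 1
Reactants: 1 5-methoxyresorcinol
Product: 2 1-methoxy-3,5-bis(methoxymethoxy)benzene
Conditions: MOMCl (2.5 equiv), i-Pr2NEt (3 equiv), CH2Cl2, 0 °C to rt
Reagents that add atoms: chloromethyl methyl ether (MOMCl), COCCl
Why: Williamson-type O-alkylation of both phenols under mild amine base installs the acetal groups that will direct the metalations of steps 2 and 4.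

Step 2
Reactants: 2 1-methoxy-3,5-bis(methoxymethoxy)benzene (two molecules)
Product: 4 4,4'-dimethoxy-2,2',6,6'-tetrakis(methoxymethoxy)-1,1'-biphenyl, via aryllithium 3 (not isolated)
Conditions: n-BuLi (1.05 equiv), THF, 0 °C to rt; anhydrous CuCl2 (1.1 equiv), −78 °C to rt
Reagents that add atoms: none
Why: Directed ortho-metalation takes place at the carbon flanked by the two chelating MOM ethers, and oxidation of the derived arylcopper species by divalent copper (oxidative homocoupling of an aryllithium) joins two such carbons, a method that tolerates four ortho-alkoxy groups.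

Step 3
Reactants: 5 1-ethynyl-4-methoxybenzene
Product: 7 N-methoxy-3-(4-methoxyphenyl)-N-methylprop-2-ynamide, via lithium acetylide 6 (not isolated)
Conditions: n-BuLi (1.0 equiv), THF, −78 °C; ClC(O)N(OMe)Me (1.1 equiv), −78 to 0 °C
Reagents that add atoms: N-methoxy-N-methylcarbamoyl chloride, CON(C)C(=O)Cl
Why: Nucleophilic acyl substitution of a carbamoyl chloride by a lithium acetylide stops at the Weinreb amide because chloride is by far the better leaving group.

Step 4
Reactants: 4 4,4'-dimethoxy-2,2',6,6'-tetrakis(methoxymethoxy)-1,1'-biphenyl; 7 N-methoxy-3-(4-methoxyphenyl)-N-methylprop-2-ynamide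
Product: 9 1-[4,4'-dimethoxy-2,2',6,6'-tetrakis(methoxymethoxy)-[1,1'-biphenyl]-3-yl]-3-(4-methoxyphenyl)prop-2-yn-1-one, via monolithiated biaryl 8 (not isolated)
Conditions: n-BuLi (0.9 equiv), THF, 0 °C; 7 (1.0 equiv), −78 to −20 °C; sat. aq NH4Cl
Reagents that add atoms: none
Why: The four remaining ring hydrogens of 4 are equivalent and each lies between a MOM ether and a methyl ether, so directed ortho-metalation with a deficit of base followed by Weinreb ketone synthesis should give one mono-acylated regioisomer, the split between mono- and bis-acylation being statistical and unreacted 4 being recovered and recycled.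

Step 5
Reactants: 9 1-[4,4'-dimethoxy-2,2',6,6'-tetrakis(methoxymethoxy)-[1,1'-biphenyl]-3-yl]-3-(4-methoxyphenyl)prop-2-yn-1-one
Product: 11 8-(2,6-dihydroxy-4-methoxyphenyl)-7-hydroxy-5-methoxy-2-(4-methoxyphenyl)-4H-chromen-4-one, via tetrahydroxy ynone 10 (not isolated)
Conditions: HCl (2 M in MeOH), 45 °C
Reagents that add atoms: none
Why: Acid-catalysed acetal cleavage frees the four phenols, and the only hydroxyl ortho to the protonated ynone adds to its anisyl-stabilised β-carbon in a 6-endo-dig oxa-Michael cyclisation, any methanol, chloride or amine adduct at that carbon collapsing to the same flavone by addition–elimination.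

Step 6
Reactants: 11 8-(2,6-dihydroxy-4-methoxyphenyl)-7-hydroxy-5-methoxy-2-(4-methoxyphenyl)-4H-chromen-4-one
Product: 13 8-(2,6-diacetoxy-3-iodo-4-methoxyphenyl)-5-methoxy-2-(4-methoxyphenyl)-4-oxo-4H-chromen-7-yl acetate (racemic axis), via iodo triol 12 (not isolated)
Conditions: NIS (1.0 equiv), DMF, −20 to 0 °C, dark; then Ac2O (6 equiv), pyridine, DMAP (cat.), 0 °C to rt
Reagents that add atoms: N-iodosuccinimide, O=C1CCC(=O)N1I; acetic anhydride, CC(=O)OC(C)=O
Why: Electrophilic aromatic iodination goes to the pendant phloroglucinol-type ring, which carries no acyl group and is far more nucleophilic than C6 of ring A and whose two open positions are enantiotopic, so one equivalent of NIS should give a single racemic mono-iodide that DMAP-catalysed O-acetylation traps before it can lose iodine.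

Step 7
Reactants: 13 8-(2,6-diacetoxy-3-iodo-4-methoxyphenyl)-5-methoxy-2-(4-methoxyphenyl)-4-oxo-4H-chromen-7-yl acetate; 14 carbon monoxide; 15 1-(benzyloxy)-4-ethynylbenzene
Product: 18 4'''-O-benzyl-5,5''-di-O-methyl-4'-O-methylcupressuflavone (racemic axis), via aryl ynone triacetate 16 (not isolated), via diethylamino enaminone 17 (not isolated)
Conditions: PdCl2(PPh3)2 (5 mol %), CO (10 bar), 15 (1.5 equiv), Et2NH–DMF (1:1), 70 °C, no copper salt
Reagents that add atoms: carbon monoxide 14, [C-]#[O+]
Why: PdCl2(PPh3)2 is reduced in the amine–alkyne medium to zerovalent palladium, which inserts into the C–I bond of 13; migratory insertion of CO gives an aroyl-palladium species, and transfer of the acetylide derived from 15 followed by reductive elimination gives ynone 16 (bonds C4a''–C4'' and C4''–C3''). The solvent amine then does two jobs, conjugate addition to the ynone and aminolysis of the three aryl acetates, which leads to the vinylogous amide 17, whose C2'' is attacked by the freed ortho hydroxyl with expulsion of Et2NH (bond O1''–C2''), that is, a 6-endo closure of ring C'' by addition–elimination. The closest known reaction type is the palladium-catalysed carbonylative Sonogashira coupling–cyclisation of 2-iodophenols, and of their acetates, with terminal alkynes to flavones in a secondary amine. The step needs the flavone rather than the aurone, which is secured because the acetate holds the phenol back until the amine has made C2'' the only electrophilic carbon, and it needs the 8''-linked regioisomer, which is secured because the acyl carbon lies between a single acyloxy group and the inert 5''-methyl ether, the remaining oxygen of that ring simply emerging as 7''-OH. Carbonylation must also outrun CO-free alkynylation and loss of iodine, which is served by CO pressure, the absence of copper salts and the acetate masking, since the masked ring cannot tautomerise and hand iodine to the amine and its C–I bond is less electron-rich. No stereocentre is created and the 8,8'' axis remains racemic.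

Step 8
Reactants: 18 4'''-O-benzyl-5,5''-di-O-methyl-4'-O-methylcupressuflavone
Product: 19 4'-O-methylcupressuflavone (CNP0322111.0, racemic axis)
Conditions: BCl3 (10 equiv), C6HMe5 (5 equiv), CH2Cl2, −78 to 0 °C; MeOH, then 1 M aq HCl
Reagents that add atoms: none
Why: In this Lewis-acid ether cleavage BCl3 with pentamethylbenzene as benzyl-cation trap removes the aryl benzyl ether at low temperature, and on warming boron held between each C4 carbonyl and its peri 5-methoxy oxygen delivers chloride to those two methyl groups only, whereas the unchelated and electron-depleted 4'-methyl ether is inert to BCl3 at 0 °C.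

Compound list
1 | 5-methoxyresorcinol | COc1cc(O)cc(O)c1 | starting material
2 | 1-methoxy-3,5-bis(methoxymethoxy)benzene | COCOc1cc(OC)cc(OCOC)c1 | intermediate
3 | [4-methoxy-2,6-bis(methoxymethoxy)phenyl]lithium | [Li]c1c(OCOC)cc(OC)cc1OCOC | intermediate (not isolated)
4 | 4,4'-dimethoxy-2,2',6,6'-tetrakis(methoxymethoxy)-1,1'-biphenyl | COCOc1cc(OC)cc(OCOC)c1-c1c(OCOC)cc(OC)cc1OCOC | intermediate
5 | 1-ethynyl-4-methoxybenzene | C#Cc1ccc(OC)cc1 | starting material
6 | lithium (4-methoxyphenyl)acetylide | [Li]C#Cc1ccc(OC)cc1 | intermediate (not isolated)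
7 | N-methoxy-3-(4-methoxyphenyl)-N-methylprop-2-ynamide | CON(C)C(=O)C#Cc1ccc(OC)cc1 | intermediate
8 | 3-lithio-4,4'-dimethoxy-2,2',6,6'-tetrakis(methoxymethoxy)-1,1'-biphenyl | [Li]c1c(OC)cc(OCOC)c(-c2c(OCOC)cc(OC)cc2OCOC)c1OCOC | intermediate (not isolated)
9 | 1-[4,4'-dimethoxy-2,2',6,6'-tetrakis(methoxymethoxy)-[1,1'-biphenyl]-3-yl]-3-(4-methoxyphenyl)prop-2-yn-1-one | COc1ccc(cc1)C#CC(=O)c1c(OC)cc(OCOC)c(-c2c(OCOC)cc(OC)cc2OCOC)c1OCOC | intermediate
10 | 1-(2,2',6,6'-tetrahydroxy-4,4'-dimethoxy-[1,1'-biphenyl]-3-yl)-3-(4-methoxyphenyl)prop-2-yn-1-one | COc1ccc(cc1)C#CC(=O)c1c(OC)cc(O)c(-c2c(O)cc(OC)cc2O)c1O | intermediate (not isolated)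
11 | 8-(2,6-dihydroxy-4-methoxyphenyl)-7-hydroxy-5-methoxy-2-(4-methoxyphenyl)-4H-chromen-4-one | COc1ccc(cc1)-c1cc(=O)c2c(OC)cc(O)c(-c3c(O)cc(OC)cc3O)c2o1 | intermediate
12 | 8-(2,6-dihydroxy-3-iodo-4-methoxyphenyl)-7-hydroxy-5-methoxy-2-(4-methoxyphenyl)-4H-chromen-4-one (racemic axis) | COc1ccc(cc1)-c1cc(=O)c2c(OC)cc(O)c(-c3c(O)cc(OC)c(I)c3O)c2o1 | intermediate (not isolated)
13 | 8-(2,6-diacetoxy-3-iodo-4-methoxyphenyl)-5-methoxy-2-(4-methoxyphenyl)-4-oxo-4H-chromen-7-yl acetate (racemic axis) | COc1ccc(cc1)-c1cc(=O)c2c(OC)cc(OC(C)=O)c(-c3c(OC(C)=O)cc(OC)c(I)c3OC(C)=O)c2o1 | intermediate (key-step precursor)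
14 | carbon monoxide | [C-]#[O+] | starting material
15 | 1-(benzyloxy)-4-ethynylbenzene | C#Cc1ccc(OCc2ccccc2)cc1 | starting material
16 | 8-{2,6-diacetoxy-3-[3-(4-benzyloxyphenyl)prop-2-ynoyl]-4-methoxyphenyl}-5-methoxy-2-(4-methoxyphenyl)-4-oxo-4H-chromen-7-yl acetate | COc1ccc(cc1)-c1cc(=O)c2c(OC)cc(OC(C)=O)c(-c3c(OC(C)=O)cc(OC)c(C(=O)C#Cc4ccc(OCc5ccccc5)cc4)c3OC(C)=O)c2o1 | intermediate (not isolated)
17 | 8-{3-[3-(4-benzyloxyphenyl)-3-(diethylamino)prop-2-enoyl]-2,6-dihydroxy-4-methoxyphenyl}-7-hydroxy-5-methoxy-2-(4-methoxyphenyl)-4H-chromen-4-one (alkene geometry not fixed) | COc1ccc(cc1)-c1cc(=O)c2c(OC)cc(O)c(-c3c(O)cc(OC)c(C(=O)C=C(N(CC)CC)c4ccc(OCc5ccccc5)cc4)c3O)c2o1 | intermediate (not isolated)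
18 | 2''-[4-(benzyloxy)phenyl]-7,7''-dihydroxy-5,5''-dimethoxy-2-(4-methoxyphenyl)-8,8''-bi(4H-chromene)-4,4''-dione (racemic axis) | COc1ccc(cc1)-c1cc(=O)c2c(OC)cc(O)c(-c3c(O)cc(OC)c4c(=O)cc(-c5ccc(OCc6ccccc6)cc5)oc34)c2o1 | intermediate (key-step product)
19 | 4'-O-methylcupressuflavone, 5,5'',7,7''-tetrahydroxy-2''-(4-hydroxyphenyl)-2-(4-methoxyphenyl)-8,8''-bi(4H-chromene)-4,4''-dione (racemic axis) | COc1ccc(-c2cc(=O)c3c(O)cc(O)c(-c4c(O)cc(O)c5c(=O)cc(-c6ccc(O)cc6)oc45)c3o2)cc1 | target

Total step count: 8. Longest linear sequence: 7 (steps 1, 2, 4, 5, 6, 7, 8). Step 3 is a one-step side branch.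

Steps most likely to fail

Step 7. Oxidative addition into the doubly ortho-substituted C–I bond may be too slow. Reductive loss of iodine, capture of the aroyl-palladium species by Et2NH, or CO-free alkynylation followed by benzofuran closure could then take over. The fallback sets out from 11 and builds ring C'' by the classical acetophenone–chalcone sequence.
- C-acetylation of the pendant ring (Ac2O, BF3·OEt2, 70 °C, Friedel–Crafts/Fries manifold, only the two equivalent positions open) should give 8-(3-acetyl-2,6-dihydroxy-4-methoxyphenyl)-7-hydroxy-5-methoxy-2-(4-methoxyphenyl)-4H-chromen-4-one F1. Any O-acetate is cleaved in the next, basic operation.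
- Claisen–Schmidt condensation with commercial 4-(benzyloxy)benzaldehyde (KOH, EtOH, rt) should give 8-{3-[(E)-3-(4-benzyloxyphenyl)prop-2-enoyl]-2,6-dihydroxy-4-methoxyphenyl}-7-hydroxy-5-methoxy-2-(4-methoxyphenyl)-4H-chromen-4-one F2.
- Catalytic I2 in DMSO at 120 °C closes and dehydrogenates F2, and the route is rejoined at 18. At that stage both phloroglucinol rings carry an acyl group, so the iodine/DMSO medium no longer meets an unprotected electron-rich ring.

Step 4. Besides the statistical limit on mono-metalation, which is met by recycling 4, acyl transfer may suffer from conjugate attack of the hindered aryllithium on the alkynyl amide or from sluggish 1,2-addition. The fallback sets out from 8, generated from 4 as before, and replaces acyl substitution by carbonyl addition and oxidation. Addition to commercial 3-(4-methoxyphenyl)prop-2-ynal at −78 °C should give racemic 1-[4,4'-dimethoxy-2,2',6,6'-tetrakis(methoxymethoxy)-[1,1'-biphenyl]-3-yl]-3-(4-methoxyphenyl)prop-2-yn-1-ol F3. MnO2 in CH2Cl2 then oxidises this doubly activated alcohol, and the route is rejoined at 9.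

Step 2. Metalation may not be fully site-selective between the MOM/MOM and the MOM/OMe positions. At the crowded copper centre, chloride transfer or protonation may compete with C–C bond formation. The fallback sets out from 3 and separates the two events. Quenching with I2 should give 2-iodo-5-methoxy-1,3-bis(methoxymethoxy)benzene F4, which can be freed from any regioisomer. A classical Ullmann homocoupling (activated Cu powder, DMF, 140 °C), well established for 2,6-dialkoxyaryl iodides, then rejoins the route at 4.

Further compounds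
F1 | step 7 | 8-(3-acetyl-2,6-dihydroxy-4-methoxyphenyl)-7-hydroxy-5-methoxy-2-(4-methoxyphenyl)-4H-chromen-4-one | COc1ccc(cc1)-c1cc(=O)c2c(OC)cc(O)c(-c3c(O)cc(OC)c(C(C)=O)c3O)c2o1
F2 | step 7 | 8-{3-[(E)-3-(4-benzyloxyphenyl)prop-2-enoyl]-2,6-dihydroxy-4-methoxyphenyl}-7-hydroxy-5-methoxy-2-(4-methoxyphenyl)-4H-chromen-4-one | COc1ccc(cc1)-c1cc(=O)c2c(OC)cc(O)c(-c3c(O)cc(OC)c(C(=O)/C=C/c4ccc(OCc5ccccc5)cc4)c3O)c2o1
F3 | step 4 | 1-[4,4'-dimethoxy-2,2',6,6'-tetrakis(methoxymethoxy)-[1,1'-biphenyl]-3-yl]-3-(4-methoxyphenyl)prop-2-yn-1-ol (racemic) | COc1ccc(cc1)C#CC(O)c1c(OC)cc(OCOC)c(-c2c(OCOC)cc(OC)cc2OCOC)c1OCOC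
F4 | step 2 | 2-iodo-5-methoxy-1,3-bis(methoxymethoxy)benzene | COCOc1cc(OC)cc(OCOC)c1I
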